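**Plan**

1. Retrosynthetic cuts: the quinone goes back to its dimethyl ether (two aryl O–CH3 bonds). The side chain is cut at the ester C–O bond, at the prenyl C=C bond (cross-metathesis) and at the carbinol C–CH2 bond (allylation of a furan aldehyde). The furan is cut at O1–C5, and the cyclopropene so revealed is cut into an aryl diazomethyl ketone and a propargyl silyl ether.
2. Enabling feature: in the furan (O1, C2 bearing the quinone, C3–H, C4 bearing the side chain, C5–H) the ring oxygen is bonded to an unsubstituted CH (C5) lying next to the branched C4. This is the pattern left when a ketone oxygen captures the CH alkene carbon of a ring-opened 3-acylcyclopropene.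
3. Forward order: carbene transfer builds the cyclopropene ring, strain-release ring opening turns it into the furan ring, and the C4 carbon is raised to the aldehyde. Allyl, isovalerate and the prenyl cap follow, and the benzene ring is oxidized to the quinone ring last.
4. The alkene and the carbinol centre are added only after the furan exists, because a rhodium ketocarbenoid cannot be trusted to prefer a terminal alkyne over a prenyl alkene.
5. Stereochemistry: the single R centre is set by reagent-controlled Brown allylboration of the furan aldehyde with the (−)-α-pinene-derived reagent; no later step breaks a bond at that carbon.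

Key step: step 3

Assumption: racemic 5 is used because its only stereocentre is erased in step 3; atom labels in the text follow the target's furan numbering (aryl on C2, side chain on C4), whereas the systematic names number the ring from the other side (aryl on C5, side chain on C3).

**Route**

Step 1
Reactants: 1 2,5-dimethoxybenzoyl chloride; 2 (trimethylsilyl)diazomethane
Product: 3 2-diazo-1-(2,5-dimethoxyphenyl)ethan-1-one
Conditions: 2 (2 equiv), THF/MeCN 1:1, 0 °C to rt
Reagents that add atoms: none
Why: C-acylation of the diazoalkane by the aroyl chloride followed by loss of the silyl group as Me3SiCl (the trimethylsilyldiazomethane form of the Arndt–Eistert diazoketone synthesis) gives the aryl diazomethyl ketone without free HCl, and the methoxy groups are inert.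

Step 2
Reactants: 3 2-diazo-1-(2,5-dimethoxyphenyl)ethan-1-one; 4 tert-butyldimethyl(prop-2-yn-1-yloxy)silane
Product: 5 [2-({[tert-butyl(dimethyl)silyl]oxy}methyl)cycloprop-2-en-1-yl](2,5-dimethoxyphenyl)methanone (racemic at the ring CH)
Conditions: Rh2(OAc)4 (2 mol %), 4 (5 equiv), CH2Cl2, 3 added by syringe pump over 8 h, 0 °C to rt
Reagents that add atoms: none
Why: Rh2(OAc)4 converts the diazoketone into an electrophilic divalent-rhodium ketocarbenoid that adds across the terminal alkyne in a [2+1] cyclopropenation, the fivefold excess of alkyne and the slow addition keeping carbene dimerization and capture by the ortho-methoxy oxygen in check, and the substrate offering no alkene that could be cyclopropanated instead.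

Step 3
Reactants: 5 [2-({[tert-butyl(dimethyl)silyl]oxy}methyl)cycloprop-2-en-1-yl](2,5-dimethoxyphenyl)methanone
Product: 6 tert-butyl{[5-(2,5-dimethoxyphenyl)furan-3-yl]methoxy}dimethylsilane
Conditions: Rh2(OAc)4 (5 mol %), ClCH2CH2Cl (0.02 M), 60 °C
Reagents that add atoms: none
Why: Rh2(OAc)4, an electrophilic divalent-rhodium Lewis acid, adds to the cyclopropene double bond at its unsubstituted carbon, the positive charge developing on the carbon that carries the silyloxymethyl group; this cyclopropyl cation opens with release of ring strain by breaking the σ bond between the ketone-bearing CH and the metalated carbon, which gives a rhodium vinylcarbene. The ketone oxygen then attacks the carbene carbon, a 1,5-oxacyclization that can also be read as a 6π electrocyclization of the metalla-oxatriene, and loss of the metal delivers the aromatic furan with the new O1–C5 bond. The closest known reaction type is the rhodium- or palladium-catalysed cycloisomerization of 3-acylcyclopropenes to furans. No stereocentre is formed, and the ring CH centre of racemic 5 disappears, so its configuration does not matter. The one selectivity needed is the choice between the two ring σ bonds; it is secured by the substitution pattern of the alkene, since the metal reaches only the CH carbon and leaves the more substituted cation, which places oxygen on C5 and the oxygenated carbon on C4.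

Step 4
Reactants: 6 tert-butyl{[5-(2,5-dimethoxyphenyl)furan-3-yl]methoxy}dimethylsilane
Product: 7 [5-(2,5-dimethoxyphenyl)furan-3-yl]methanol
Conditions: Bu4NF (1.2 equiv), THF, 0 °C to rt; aqueous work-up
Reagents that add atoms: none
Why: Fluoride cleaves the Si–O bond of the primary silyl ether (standard TBS removal), and the furan and the aryl methyl ethers are inert to Bu4NF.

Step 5
Reactants: 7 [5-(2,5-dimethoxyphenyl)furan-3-yl]methanol
Product: 8 5-(2,5-dimethoxyphenyl)furan-3-carbaldehyde
Conditions: Dess–Martin periodinane (1.2 equiv), CH2Cl2, 0 °C to rt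
Reagents that add atoms: none
Why: Dess–Martin oxidation takes the primary furylmethanol to the aldehyde under mild conditions without over-oxidation and without touching the electron-rich furan or arene.

Step 6
Reactants: 8 5-(2,5-dimethoxyphenyl)furan-3-carbaldehyde; 9 B-allylbis(isopinocampheyl)borane of the (−)-α-pinene series (lIpc2B-allyl, commercial solution)
Product: 11 (R)-1-[5-(2,5-dimethoxyphenyl)furan-3-yl]but-3-en-1-ol, via borinate ester 10 (not isolated)
Conditions: 9 (1.5 equiv), Et2O, −78 °C; then 3 M NaOH, 30% H2O2, 0 °C to rt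
Reagents that add atoms: none
Why: Brown allylboration proceeds through a closed six-membered chair transition state in which the isopinocampheyl groups of the (−)-α-pinene series direct the allyl group to the Re face of the aromatic aldehyde, which sets the R carbinol centre (the mirror image of the S alcohol that the (+)-α-pinene reagent gives with benzaldehyde), and the oxidative work-up frees the alcohol from the borinate.

Step 7
Reactants: 11 (R)-1-[5-(2,5-dimethoxyphenyl)furan-3-yl]but-3-en-1-ol; 12 3-methylbutanoyl chloride (isovaleryl chloride)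
Product: 13 (R)-1-[5-(2,5-dimethoxyphenyl)furan-3-yl]but-3-en-1-yl 3-methylbutanoate
Conditions: 12 (1.3 equiv), Et3N, DMAP (10 mol %), CH2Cl2, 0 °C
Reagents that add atoms: none
Why: DMAP-catalysed O-acylation with the acid chloride forms the ester through an acylpyridinium intermediate without breaking the C–O bond of the carbinol, so the R configuration is retained.

Step 8
Reactants: 13 (R)-1-[5-(2,5-dimethoxyphenyl)furan-3-yl]but-3-en-1-yl 3-methylbutanoate; 14 2-methylbut-2-ene
Product: 15 (R)-1-[5-(2,5-dimethoxyphenyl)furan-3-yl]-4-methylpent-3-en-1-yl 3-methylbutanoate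
Conditions: second-generation Grubbs catalyst RuCl2(=CHPh)(PCy3)(H2IMes) (5 mol %), 14 (large excess, co-solvent), CH2Cl2, 40 °C, sealed tube
Reagents that add atoms: none
Why: Olefin cross-metathesis of the terminal alkene with a large excess of 2-methylbut-2-ene caps the allyl group as the trisubstituted prenyl alkene with loss of propene, and neither the aromatic furan, the ester nor the hindered product alkene engages the ruthenium carbene further.

Step 9
Reactants: 15 (R)-1-[5-(2,5-dimethoxyphenyl)furan-3-yl]-4-methylpent-3-en-1-yl 3-methylbutanoate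
Product: 16 (R)-1-[5-(3,6-dioxocyclohexa-1,4-dien-1-yl)furan-3-yl]-4-methylpent-3-en-1-yl 3-methylbutanoate (CNP0219765.1)
Conditions: (NH4)2Ce(NO3)6 (2.5 equiv), MeCN/H2O 2:1, 0 °C, 15 min
Reagents that add atoms: water, O
Why: Oxidative demethylation of the para-dimethoxyarene by tetravalent cerium passes through the arene radical cation, water adds at the two methoxy-bearing carbons and methanol leaves to give the 1,4-benzoquinone, which in turn deactivates the attached furan toward further oxidation, and no bond at the stereocentre is touched.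

**Compound list**

1 | 2,5-dimethoxybenzoyl chloride | COc1ccc(OC)c(c1)C(=O)Cl | starting material
2 | (trimethylsilyl)diazomethane | C[Si](C)(C)C=[N+]=[N-] | starting material
3 | 2-diazo-1-(2,5-dimethoxyphenyl)ethan-1-one | COc1ccc(OC)c(c1)C(=O)C=[N+]=[N-] | intermediate
4 | tert-butyldimethyl(prop-2-yn-1-yloxy)silane | C#CCO[Si](C)(C)C(C)(C)C | starting material
5 | [2-({[tert-butyl(dimethyl)silyl]oxy}methyl)cycloprop-2-en-1-yl](2,5-dimethoxyphenyl)methanone, racemic at the ring CH | COc1ccc(OC)c(c1)C(=O)C1C=C1CO[Si](C)(C)C(C)(C)C | intermediate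
6 | tert-butyl{[5-(2,5-dimethoxyphenyl)furan-3-yl]methoxy}dimethylsilane | COc1ccc(OC)c(c1)-c1cc(CO[Si](C)(C)C(C)(C)C)co1 | intermediate
7 | [5-(2,5-dimethoxyphenyl)furan-3-yl]methanol | COc1ccc(OC)c(c1)-c1cc(CO)co1 | intermediate
8 | 5-(2,5-dimethoxyphenyl)furan-3-carbaldehyde | COc1ccc(OC)c(c1)-c1cc(C=O)co1 | intermediate
9 | B-allylbis(isopinocampheyl)borane of the (−)-α-pinene series (lIpc2B-allyl); each isopinocampheyl group has the configuration that gives (1S,2S,3S,5R)-(+)-isopinocampheol on oxidation | C=CCB([C@H]1C[C@H]2C[C@@H]([C@@H]1C)C2(C)C)[C@H]1C[C@H]2C[C@@H]([C@@H]1C)C2(C)C | starting material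
10 | (R)-1-[5-(2,5-dimethoxyphenyl)furan-3-yl]but-3-en-1-yl bis(isopinocampheyl)borinate, formed in the flask and not isolated | COc1ccc(OC)c(c1)-c1cc(co1)[C@@H](CC=C)OB([C@H]1C[C@H]2C[C@@H]([C@@H]1C)C2(C)C)[C@H]1C[C@H]2C[C@@H]([C@@H]1C)C2(C)C | intermediate
11 | (R)-1-[5-(2,5-dimethoxyphenyl)furan-3-yl]but-3-en-1-ol | COc1ccc(OC)c(c1)-c1cc(co1)[C@@H](CC=C)O | intermediate
12 | 3-methylbutanoyl chloride (isovaleryl chloride) | CC(C)CC(=O)Cl | starting material
13 | (R)-1-[5-(2,5-dimethoxyphenyl)furan-3-yl]but-3-en-1-yl 3-methylbutanoate | COc1ccc(OC)c(c1)-c1cc(co1)[C@@H](CC=C)OC(=O)CC(C)C | intermediate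
14 | 2-methylbut-2-ene | CC=C(C)C | starting material
15 | (R)-1-[5-(2,5-dimethoxyphenyl)furan-3-yl]-4-methylpent-3-en-1-yl 3-methylbutanoate | COc1ccc(OC)c(c1)-c1cc(co1)[C@@H](CC=C(C)C)OC(=O)CC(C)C | intermediate
16 | (R)-1-[5-(3,6-dioxocyclohexa-1,4-dien-1-yl)furan-3-yl]-4-methylpent-3-en-1-yl 3-methylbutanoate | CC(C)=CC[C@@H](OC(=O)CC(C)C)c1coc(C2=CC(=O)C=CC2=O)c1 | target

**Totals**

Total step count: 9. Longest linear sequence: 9 steps (1 to 16).

**Steps most likely to fail**

Step 2. The carbene transfer may be diverted. The ketocarbenoid can dimerize or be trapped by its own ortho-methoxy oxygen as a cyclic oxonium ylide. A stepwise addition through a vinyl cation would close the wrong, 2,5-disubstituted furan directly. The cyclopropene may also open on the catalyst before isolation, which is harmless because it gives 6.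

Fallback: the route sets out from alkyne 4 with the better-behaved ester carbenoid. Rh2(OAc)4-catalysed cyclopropenation with ethyl diazoacetate should give ethyl 2-({[tert-butyl(dimethyl)silyl]oxy}methyl)cycloprop-2-ene-1-carboxylate F1. MeNH(OMe)·HCl and iPrMgCl in THF at −20 °C should turn the ester into 2-({[tert-butyl(dimethyl)silyl]oxy}methyl)-N-methoxy-N-methylcycloprop-2-ene-1-carboxamide F2. Addition of 2,5-dimethoxyphenylmagnesium bromide (from 2-bromo-1,4-dimethoxybenzene and Mg) at −78 to 0 °C then returns to the route at ketone 5.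

Step 3. The ring may open at the other σ bond, putting oxygen on the substituted carbon (2,5-disubstituted furan), or the vinylcarbene may oligomerize instead of closing.

Fallback: the furan is built by carbonyl condensation, setting out from diazoketone 3. Aqueous 48% HBr in Et2O at 0 °C should give 2-bromo-1-(2,5-dimethoxyphenyl)ethan-1-one F3. C-alkylation of the sodium enolate of ethyl 3-oxopropanoate (from ethyl acetate, ethyl formate and NaH) in THF should give ethyl 4-(2,5-dimethoxyphenyl)-2-formyl-4-oxobutanoate F4. TsOH in hot toluene should close this 1,4-ketoaldehyde by Paal–Knorr cyclodehydration to ethyl 5-(2,5-dimethoxyphenyl)furan-3-carboxylate F5. LiAlH4 in THF at 0 °C reduces the ester and returns to the route at alcohol 7.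

Step 9. Over-oxidation is possible: the cerium oxidant may attack the free α-position C5 of the electron-rich furan or the prenyl alkene, and the nitric acid formed may ionize the furylmethyl ester.

Fallback: the quinone is unmasked early, where the formyl group deactivates C5 and no alkene is present, and the arene is then carried as a silyl-protected hydroquinone. The sequence sets out from aldehyde 8 and runs as follows.
- (NH4)2Ce(NO3)6 in MeCN/H2O at 0 °C should give 5-(3,6-dioxocyclohexa-1,4-dien-1-yl)furan-3-carbaldehyde F6.
- Na2S2O4 in EtOAc/H2O reduces it to 5-(2,5-dihydroxyphenyl)furan-3-carbaldehyde F7.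
- TBSCl and imidazole in DMF give 5-{2,5-bis[(tert-butyldimethylsilyl)oxy]phenyl}furan-3-carbaldehyde F8.
- Allylboration with 9 at −78 °C gives the bis(isopinocampheyl)borinate F9, and work-up with NaBO3·4H2O gives (R)-1-(5-{2,5-bis[(tert-butyldimethylsilyl)oxy]phenyl}furan-3-yl)but-3-en-1-ol F10.
- Acylation with 12 (Et3N, DMAP) gives the corresponding 3-methylbutanoate F11.
- Cross-metathesis with 14 and the second-generation Grubbs catalyst gives (R)-1-(5-{2,5-bis[(tert-butyldimethylsilyl)oxy]phenyl}furan-3-yl)-4-methylpent-3-en-1-yl 3-methylbutanoate F12.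
- HF·pyridine in THF gives (R)-1-[5-(2,5-dihydroxyphenyl)furan-3-yl]-4-methylpent-3-en-1-yl 3-methylbutanoate F13.
- Ag2O in Et2O oxidizes the hydroquinone and returns to the route at target 16.

**Further compounds**

F1 | step 2 | ethyl 2-({[tert-butyl(dimethyl)silyl]oxy}methyl)cycloprop-2-ene-1-carboxylate | CCOC(=O)C1C=C1CO[Si](C)(C)C(C)(C)C
F2 | step 2 | 2-({[tert-butyl(dimethyl)silyl]oxy}methyl)-N-methoxy-N-methylcycloprop-2-ene-1-carboxamide | CON(C)C(=O)C1C=C1CO[Si](C)(C)C(C)(C)C
F3 | step 3 | 2-bromo-1-(2,5-dimethoxyphenyl)ethan-1-one | COc1ccc(OC)c(c1)C(=O)CBr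
F4 | step 3 | ethyl 4-(2,5-dimethoxyphenyl)-2-formyl-4-oxobutanoate | CCOC(=O)C(C=O)CC(=O)c1cc(OC)ccc1OC
F5 | step 3 | ethyl 5-(2,5-dimethoxyphenyl)furan-3-carboxylate | CCOC(=O)c1coc(c1)-c1cc(OC)ccc1OC
F6 | step 9 | 5-(3,6-dioxocyclohexa-1,4-dien-1-yl)furan-3-carbaldehyde | O=Cc1coc(c1)C1=CC(=O)C=CC1=O
F7 | step 9 | 5-(2,5-dihydroxyphenyl)furan-3-carbaldehyde | O=Cc1coc(c1)-c1cc(O)ccc1O
F8 | step 9 | 5-{2,5-bis[(tert-butyldimethylsilyl)oxy]phenyl}furan-3-carbaldehyde | O=Cc1coc(c1)-c1cc(O[Si](C)(C)C(C)(C)C)ccc1O[Si](C)(C)C(C)(C)C
F9 | step 9 | (R)-1-(5-{2,5-bis[(tert-butyldimethylsilyl)oxy]phenyl}furan-3-yl)but-3-en-1-yl bis(isopinocampheyl)borinate | CC(C)(C)[Si](C)(C)Oc1ccc(O[Si](C)(C)C(C)(C)C)c(c1)-c1cc(co1)[C@@H](CC=C)OB([C@H]1C[C@H]2C[C@@H]([C@@H]1C)C2(C)C)[C@H]1C[C@H]2C[C@@H]([C@@H]1C)C2(C)C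
F10 | step 9 | (R)-1-(5-{2,5-bis[(tert-butyldimethylsilyl)oxy]phenyl}furan-3-yl)but-3-en-1-ol | CC(C)(C)[Si](C)(C)Oc1ccc(O[Si](C)(C)C(C)(C)C)c(c1)-c1cc(co1)[C@@H](CC=C)O
F11 | step 9 | (R)-1-(5-{2,5-bis[(tert-butyldimethylsilyl)oxy]phenyl}furan-3-yl)but-3-en-1-yl 3-methylbutanoate | CC(C)(C)[Si](C)(C)Oc1ccc(O[Si](C)(C)C(C)(C)C)c(c1)-c1cc(co1)[C@@H](CC=C)OC(=O)CC(C)C
F12 | step 9 | (R)-1-(5-{2,5-bis[(tert-butyldimethylsilyl)oxy]phenyl}furan-3-yl)-4-methylpent-3-en-1-yl 3-methylbutanoate | CC(C)(C)[Si](C)(C)Oc1ccc(O[Si](C)(C)C(C)(C)C)c(c1)-c1cc(co1)[C@@H](CC=C(C)C)OC(=O)CC(C)C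
F13 | step 9 | (R)-1-[5-(2,5-dihydroxyphenyl)furan-3-yl]-4-methylpent-3-en-1-yl 3-methylbutanoate | Oc1ccc(O)c(c1)-c1cc(co1)[C@@H](CC=C(C)C)OC(=O)CC(C)C
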